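**Plan**

1. Retrosynthetic cuts, in order: the C6–C1' bond to the geranyl chain; the two MOM acetals; C3–H (alcohol back to ketone); the C2–C3 bond of the pyran ring; then O1–C2 (aryloxyisobutyric acid arm) and C4a–C4 (allyl arm).
2. Forward: ring A is bought as 2,4,6-trihydroxybenzophenone. Bis-MOM protection leaves only the chelated hydroxyl, which sends an allyl group to C4a (Claisen) and then carries the C(CH3)2CO2H arm; the allyl group is cut down to the C3 aldehyde.
3. The pyranone ring closes by a carbene-catalysed decarboxylative radical acylation that joins C3 to C2. Ketone reduction, MOM removal and C-geranylation at the one free carbon of ring A follow.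
4. Enabling feature: C2 of the pyran ring is fully substituted and bears O1 and two methyl groups, so it can be generated as a tertiary α-aryloxyalkyl radical from a carboxylic acid. C3 is a carbinol carbon one oxidation level below an acyl carbon, tied through C4 to C4a, ortho to the O1-bearing C8a.
5. Stereochemistry: C3 (R), the only stereocentre, comes from the (S)-CBS catalyst in the ketone reduction; the E olefin is bought with geranyl bromide.

Key step: step 7

Remark: read from the SMILES, the carbinol carbon C3 is R and the C2'=C3' olefin of the side chain is E; chroman numbering (O1, C2, C3, C4, C4a, C5–C8, C8a) is used throughout.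

**Step 1**
Reactants: 1 2,4,6-trihydroxybenzophenone; 2 chloromethyl methyl ether
Product: 3 (2-hydroxy-4,6-bis(methoxymethoxy)phenyl)(phenyl)methanone
Conditions: MOMCl (2.2 equiv), i-Pr2NEt, CH2Cl2, 0 °C to rt
Reagents that add atoms: chloromethyl methyl ether 2, COCCl
Why: One ortho hydroxyl stays locked in a hydrogen bond to the benzoyl carbonyl and is the least nucleophilic, so O-alkylation (Williamson-type acetal ether formation) should stop at the 4,6-bis-ether and leave the chelated 2-OH free.

**Step 2**
Reactants: 3 (2-hydroxy-4,6-bis(methoxymethoxy)phenyl)(phenyl)methanone; 4 allyl bromide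
Product: 5 [2-(allyloxy)-4,6-bis(methoxymethoxy)phenyl](phenyl)methanone
Conditions: allyl bromide, K2CO3, DMF, 60 °C
Reagents that add atoms: allyl bromide 4, C=CCBr
Why: Williamson ether synthesis on the remaining phenoxide, which reacts once the hydrogen bond is broken by carbonate in a dipolar solvent at raised temperature.

**Step 3**
Reactants: 5 [2-(allyloxy)-4,6-bis(methoxymethoxy)phenyl](phenyl)methanone
Product: 7 (3-allyl-2-hydroxy-4,6-bis(methoxymethoxy)phenyl)(phenyl)methanone, via ortho-dienone 6 (not isolated)
Conditions: N,N-diethylaniline, 190 °C, sealed tube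
Reagents that add atoms: none
Why: Aromatic Claisen rearrangement, a [3,3]-sigmatropic shift to the only unsubstituted ortho carbon (the other bears the benzoyl group), followed by enolisation of the dienone; the basic amine solvent protects the MOM acetals.

**Step 4**
Reactants: 7 (3-allyl-2-hydroxy-4,6-bis(methoxymethoxy)phenyl)(phenyl)methanone; 8 1,1,1-trichloro-2-methylpropan-2-ol (chloretone)
Product: 10 2-[6-allyl-2-benzoyl-3,5-bis(methoxymethoxy)phenoxy]-2-methylpropanoic acid, via acyl chloride 9 (not isolated)
Conditions: chloretone, powdered NaOH, acetone, 0 °C to rt; work-up with aqueous citric acid to pH 4 at 0 °C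
Reagents that add atoms: 1,1,1-trichloro-2-methylpropan-2-ol 8, CC(C)(O)C(Cl)(Cl)Cl; sodium hydroxide, [Na+].[OH-] (oxygen of the acid OH)
Why: Bargellini reaction, in which base turns chloretone into a gem-dichloroepoxide that the hindered phenoxide opens at the tertiary carbon and the resulting acyl chloride is hydrolysed; this is the standard entry to hindered α-aryloxyisobutyric acids, and the MOM ethers, allyl group and diaryl ketone are stable to hydroxide.

**Step 5**
Reactants: 10 2-[6-allyl-2-benzoyl-3,5-bis(methoxymethoxy)phenoxy]-2-methylpropanoic acid; 11 N-hydroxyphthalimide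
Product: 12 1,3-dioxoisoindolin-2-yl 2-[6-allyl-2-benzoyl-3,5-bis(methoxymethoxy)phenoxy]-2-methylpropanoate
Conditions: N-hydroxyphthalimide, N,N'-diisopropylcarbodiimide, DMAP (cat.), CH2Cl2, rt
Reagents that add atoms: N-hydroxyphthalimide 11, O=C1c2ccccc2C(=O)N1O
Why: Carbodiimide (Steglich-type) esterification, the routine preparation of redox-active N-acyloxyphthalimides, which is well established for α-aryloxyisobutyric acids.

**Step 6**
Reactants: 12 1,3-dioxoisoindolin-2-yl 2-[6-allyl-2-benzoyl-3,5-bis(methoxymethoxy)phenoxy]-2-methylpropanoate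
Product: 14 1,3-dioxoisoindolin-2-yl 2-[2-benzoyl-3,5-bis(methoxymethoxy)-6-(2-oxoethyl)phenoxy]-2-methylpropanoate, via vicinal diol 13 (not isolated)
Conditions: OsO4 (cat.), NaIO4, 2,6-lutidine, dioxane/H2O, rt; the aldehyde is used crude
Reagents that add atoms: OsO4, O=[Os](=O)(=O)=O (catalytic carrier of the oxygen); NaIO4, [Na+].[O-]I(=O)(=O)=O (terminal oxygen source)
Why: Lemieux–Johnson oxidation, in which the terminal alkene is the only site that OsO4 dihydroxylates and periodate cleaves the diol to the arylacetaldehyde; the non-nucleophilic lutidine buffer should leave the hindered active ester and the acetals intact.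

**Step 7**
Reactants: 14 1,3-dioxoisoindolin-2-yl 2-[2-benzoyl-3,5-bis(methoxymethoxy)-6-(2-oxoethyl)phenoxy]-2-methylpropanoate
Product: 16 8-benzoyl-5,7-bis(methoxymethoxy)-2,2-dimethylchroman-3-one, via enaminol 15 (not isolated)
Conditions: 3-(2,6-diisopropylphenyl)-5,6,7,8-tetrahydro-4H-cyclohepta[d]thiazol-3-ium perchlorate (10 mol%), Cs2CO3 (20 mol%), DMSO (0.02 M), 60 °C, argon
Reagents that add atoms: none
Why: Proposed new method: the thiazol-2-ylidene adds to the aldehyde of 14 to give enaminol 15, whose enolate passes one electron to the N-acyloxyphthalimide; loss of phthalimide anion and CO2 leaves a tertiary α-aryloxyalkyl radical at C2 and the persistent carbene-bound ketyl radical at C3 in one molecule, and their combination followed by expulsion of the carbene forms the C2–C3 bond and the ketone. The closest known reaction type is the carbene-catalysed decarboxylative radical coupling of aldehydes (aliphatic ones included) with tertiary N-acyloxyphthalimides to give hindered ketones, which is known between two molecules and is proposed here as a ring closure with an α-aryloxy radical. The dihydropyranone ring closes as a six-membered ring by recombination of the two radical centres (collapse of a 1,6-diradical; no alkene terminus is involved). No stereocentre is formed, since C2 carries two methyl groups and C3 becomes a carbonyl carbon; C3 is set in step 8. The step needs ring closure to win over aldol self-condensation of the arylacetaldehyde, hydrogen transfer between the two radicals and intermolecular coupling; the ortho placement of the two arms on C4a and C8a, the gem-dimethyl group at C2, the persistence of the ketyl radical and the dilution should secure this, and the site of radical formation is fixed by the carboxyl group.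

**Step 8**
Reactants: 16 8-benzoyl-5,7-bis(methoxymethoxy)-2,2-dimethylchroman-3-one
Product: 17 [(3R)-3-hydroxy-5,7-bis(methoxymethoxy)-2,2-dimethylchroman-8-yl](phenyl)methanone
Conditions: (S)-2-methyl-CBS-oxazaborolidine (20 mol%), BH3·SMe2 (0.7 equiv), THF, −30 °C; MeOH quench
Reagents that add atoms: none
Why: Corey–Bakshi–Shibata reduction, in which the ketone binds the ring boron anti to the bulky quaternary C2 and hydride is delivered to one face, so the (S)-catalyst (which gives (R)-1-phenylethanol from acetophenone) should give the (R)-alcohol because C2 takes both the steric role and the priority rank of the phenyl group; the twisted, doubly ortho-oxygenated diaryl ketone is the slower carbonyl and should survive a limiting amount of borane.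

**Step 9**
Reactants: 17 [(3R)-3-hydroxy-5,7-bis(methoxymethoxy)-2,2-dimethylchroman-8-yl](phenyl)methanone
Product: 18 [(3R)-3,5,7-trihydroxy-2,2-dimethylchroman-8-yl](phenyl)methanone
Conditions: HCl (3 M aq.), MeOH, 50 °C
Reagents that add atoms: none
Why: Acid-catalysed acetal exchange removes both MOM groups as dimethoxymethane; the homobenzylic secondary alcohol at C3 cannot ionise and the chroman ether is stable to dilute acid, so the stereocentre is untouched.

**Step 10**
Reactants: 18 [(3R)-3,5,7-trihydroxy-2,2-dimethylchroman-8-yl](phenyl)methanone; 19 geranyl bromide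
Product: 20 [(3R)-6-[(2E)-3,7-dimethylocta-2,6-dienyl]-3,5,7-trihydroxy-2,2-dimethylchroman-8-yl](phenyl)methanone (target)
Conditions: geranyl bromide (1.0 equiv), KOH (10% aq.), 0 °C to rt
Reagents that add atoms: geranyl bromide 19, CC(C)=CCC/C(C)=C/CBr
Why: C-alkylation of the ambident acylphloroglucinol phenoxide in water, where hydrogen bonding to oxygen favours attack through carbon; C6 is the only unsubstituted ring carbon and lies between the two hydroxyls, and direct displacement at the primary allylic bromide keeps the E olefin.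

**Compound list**

1 | 2,4,6-trihydroxybenzophenone | O=C(c1ccccc1)c1c(O)cc(O)cc1O | starting material
2 | chloromethyl methyl ether | COCCl | starting material
3 | (2-hydroxy-4,6-bis(methoxymethoxy)phenyl)(phenyl)methanone | O=C(c1ccccc1)c1c(O)cc(OCOC)cc1OCOC | intermediate
4 | allyl bromide | C=CCBr | starting material
5 | [2-(allyloxy)-4,6-bis(methoxymethoxy)phenyl](phenyl)methanone | O=C(c1ccccc1)c1c(OCC=C)cc(OCOC)cc1OCOC | intermediate
6 | 6-allyl-2-benzoyl-3,5-bis(methoxymethoxy)cyclohexa-2,4-dien-1-one (racemic, not isolated) | O=C(c1ccccc1)C1=C(OCOC)C=C(OCOC)C(CC=C)C1=O | intermediate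
7 | (3-allyl-2-hydroxy-4,6-bis(methoxymethoxy)phenyl)(phenyl)methanone | O=C(c1ccccc1)c1c(O)c(CC=C)c(OCOC)cc1OCOC | intermediate
8 | 1,1,1-trichloro-2-methylpropan-2-ol (chloretone) | CC(C)(O)C(Cl)(Cl)Cl | starting material
9 | 2-[6-allyl-2-benzoyl-3,5-bis(methoxymethoxy)phenoxy]-2-methylpropanoyl chloride (not isolated) | O=C(c1ccccc1)c1c(OC(C)(C)C(=O)Cl)c(CC=C)c(OCOC)cc1OCOC | intermediate
10 | 2-[6-allyl-2-benzoyl-3,5-bis(methoxymethoxy)phenoxy]-2-methylpropanoic acid | O=C(c1ccccc1)c1c(OC(C)(C)C(=O)O)c(CC=C)c(OCOC)cc1OCOC | intermediate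
11 | N-hydroxyphthalimide | O=C1c2ccccc2C(=O)N1O | starting material
12 | 1,3-dioxoisoindolin-2-yl 2-[6-allyl-2-benzoyl-3,5-bis(methoxymethoxy)phenoxy]-2-methylpropanoate | O=C(c1ccccc1)c1c(OC(C)(C)C(=O)ON2C(=O)c3ccccc3C2=O)c(CC=C)c(OCOC)cc1OCOC | intermediate
13 | 1,3-dioxoisoindolin-2-yl 2-[2-benzoyl-6-(2,3-dihydroxypropyl)-3,5-bis(methoxymethoxy)phenoxy]-2-methylpropanoate (racemic at the carbinol carbon, not isolated) | O=C(c1ccccc1)c1c(OC(C)(C)C(=O)ON2C(=O)c3ccccc3C2=O)c(CC(O)CO)c(OCOC)cc1OCOC | intermediate
14 | 1,3-dioxoisoindolin-2-yl 2-[2-benzoyl-3,5-bis(methoxymethoxy)-6-(2-oxoethyl)phenoxy]-2-methylpropanoate | O=C(c1ccccc1)c1c(OC(C)(C)C(=O)ON2C(=O)c3ccccc3C2=O)c(CC=O)c(OCOC)cc1OCOC | intermediate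
15 | enaminol adduct of 14 with 3-(2,6-diisopropylphenyl)-5,6,7,8-tetrahydro-4H-cyclohepta[d]thiazol-2-ylidene (enol geometry not defined, not isolated) | O=C(c1ccccc1)c1c(OC(C)(C)C(=O)ON2C(=O)c3ccccc3C2=O)c(CC(O)=C2SC3=C(CCCCC3)N2c2c(C(C)C)cccc2C(C)C)c(OCOC)cc1OCOC | intermediate
16 | 8-benzoyl-5,7-bis(methoxymethoxy)-2,2-dimethylchroman-3-one | CC1(C)Oc2c(C(=O)c3ccccc3)c(OCOC)cc(OCOC)c2CC1=O | intermediate
17 | [(3R)-3-hydroxy-5,7-bis(methoxymethoxy)-2,2-dimethylchroman-8-yl](phenyl)methanone | CC1(C)Oc2c(C(=O)c3ccccc3)c(OCOC)cc(OCOC)c2C[C@H]1O | intermediate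
18 | [(3R)-3,5,7-trihydroxy-2,2-dimethylchroman-8-yl](phenyl)methanone | CC1(C)Oc2c(C(=O)c3ccccc3)c(O)cc(O)c2C[C@H]1O | intermediate
19 | geranyl bromide, (2E)-1-bromo-3,7-dimethylocta-2,6-diene | CC(C)=CCC/C(C)=C/CBr | starting material
20 | [(3R)-6-[(2E)-3,7-dimethylocta-2,6-dienyl]-3,5,7-trihydroxy-2,2-dimethylchroman-8-yl](phenyl)methanone | CC(C)=CCC/C(C)=C/Cc1c(O)c2c(c(C(=O)c3ccccc3)c1O)OC(C)(C)[C@H](O)C2 | target

**Step count and risks**

Total step count: 10. Longest linear sequence: 10 steps (from 1 to 20).

Steps most likely to fail: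

Step 7. The ring closure may lose to base-induced aldol self-condensation of the arylacetaldehyde, to hydrogen transfer between the two radical centres (giving the isopropenyl ether) or to coupling between molecules. The fallback uses known chemistry and closes the same ring through the O1–C2 bond instead. It sets out from 7. Olefin cross-metathesis with 2-methyl-2-butene (second-generation Grubbs catalyst (H2IMes)(PCy3)Cl2Ru=CHPh, CH2Cl2, 40 °C) should give the prenyl phenol (2-hydroxy-4,6-bis(methoxymethoxy)-3-(3-methylbut-2-enyl)phenyl)(phenyl)methanone F1. Shi epoxidation with the D-fructose-derived ketone and KHSO5 (as the triple salt 2KHSO5·KHSO4·K2SO4, K2CO3 buffer, MeCN/dimethoxymethane/H2O, 0 °C) should give the (R)-epoxide [2-hydroxy-3-{[(2R)-3,3-dimethyloxiran-2-yl]methyl}-4,6-bis(methoxymethoxy)phenyl](phenyl)methanone F2. Camphorsulfonic acid (cat.) in CH2Cl2 at 0 °C should then bring about the 6-endo opening of the epoxide by the phenol at the tertiary carbon, with the configuration at C3 retained. The fallback comes back to the route at 17.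

Step 10. O-alkylation at the 5-hydroxyl, or a second alkylation at C6 with loss of aromaticity, may outrun the single C-alkylation. The fallback sets out from 17. Iodination at C6, the only free and triply oxygen-activated ring carbon (N-iodosuccinimide, DMF, rt), should give [(3R)-3-hydroxy-6-iodo-5,7-bis(methoxymethoxy)-2,2-dimethylchroman-8-yl](phenyl)methanone F3. Stille coupling with tributyl[(2E)-3,7-dimethylocta-2,6-dien-1-yl]stannane (Pd(PPh3)4, DMF, 90 °C) should give [(3R)-6-[(2E)-3,7-dimethylocta-2,6-dienyl]-3-hydroxy-5,7-bis(methoxymethoxy)-2,2-dimethylchroman-8-yl](phenyl)methanone F4. Removal of the MOM groups (HCl, MeOH, rt) comes back to the route at 20.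

Step 8. Hydride delivery to the diaryl ketone may compete with reduction of the ring ketone, so that a limiting amount of borane gives mixtures. The fallback sets out from 16. Both carbonyl groups are reduced on purpose with an excess of BH3·SMe2 and the same (S)-catalyst (THF, −30 °C to 0 °C), which should give the diol (3R)-8-[hydroxy(phenyl)methyl]-5,7-bis(methoxymethoxy)-2,2-dimethylchroman-3-ol F5 as a mixture of epimers at the benzhydrol carbon. MnO2 (CH2Cl2, rt) should then oxidise only the doubly benzylic carbinol back to the ketone and leave the aliphatic C3 alcohol. The fallback comes back to the route at 17.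

**Further compounds**

F1 | step 7 | (2-hydroxy-4,6-bis(methoxymethoxy)-3-(3-methylbut-2-enyl)phenyl)(phenyl)methanone | O=C(c1ccccc1)c1c(O)c(CC=C(C)C)c(OCOC)cc1OCOC
F2 | step 7 | [2-hydroxy-3-{[(2R)-3,3-dimethyloxiran-2-yl]methyl}-4,6-bis(methoxymethoxy)phenyl](phenyl)methanone | O=C(c1ccccc1)c1c(O)c(C[C@H]2OC2(C)C)c(OCOC)cc1OCOC
F3 | step 10 | [(3R)-3-hydroxy-6-iodo-5,7-bis(methoxymethoxy)-2,2-dimethylchroman-8-yl](phenyl)methanone | CC1(C)Oc2c(C(=O)c3ccccc3)c(OCOC)c(I)c(OCOC)c2C[C@H]1O
F4 | step 10 | [(3R)-6-[(2E)-3,7-dimethylocta-2,6-dienyl]-3-hydroxy-5,7-bis(methoxymethoxy)-2,2-dimethylchroman-8-yl](phenyl)methanone | CC(C)=CCC/C(C)=C/Cc1c(OCOC)c2c(c(C(=O)c3ccccc3)c1OCOC)OC(C)(C)[C@H](O)C2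
F5 | step 8 | (3R)-8-[hydroxy(phenyl)methyl]-5,7-bis(methoxymethoxy)-2,2-dimethylchroman-3-ol (epimers at the benzhydrol carbon) | CC1(C)Oc2c(C(O)c3ccccc3)c(OCOC)cc(OCOC)c2C[C@H]1O
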